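## The problem

The target 17 is 5,7-dihydroxy-2-(4-hydroxyphenyl)-3,6,8-trimethoxychromen-4-one. It is a flavonol methyl ether in which ring A (C4a, C5–C8, C8a) is fused to the pyranone ring C across C4a=C8a, and ring B is a 4-hydroxyphenyl group on C2. Ring A carries no hydrogen: C5, C6, C7 and C8 bear OH, OMe, OH and OMe in turn. The task is therefore to build a hexasubstituted benzene and to tell O6 and O8 (methylated) from O5 and O7 (free). There are no stereocentres, so any centre that appears on the way is transient and needs no control. Three parts are sensitive: the pyranone opens with hard nucleophiles and strong base, the polyhydroxylated ring A oxidises to a quinone in base and air, and the ethers next to the C4 carbonyl respond first to Lewis acids. Two handles for sorting the phenols are built into the skeleton: the 5-OH is chelated to the C4 carbonyl and is alkylated last, while the 7-OH and 4'-OH are vinylogous acids and are alkylated first. The feature that opens the route is that C5–C8 with their four oxygens are exactly the four carbons of a squaric ester, and that the bond they are fused to, C4a=C8a, is the C3=C2 double bond of a 4-pyranone. Ring A can therefore be grown by benzannulation on a finished ring B–ring C unit.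

## Retrosynthesis

**17 ⇒ 16 ⇒ 15 ⇒ 14.** The last operations are placed on oxygen. Cutting the two O–benzyl bonds of 16 (O7, O4'), then its O6–methyl bond, leads to 15 and, after removing its benzyl groups, to the tetraphenol 14. The neighbouring choice, carrying O6 and O7 differently substituted through the ring construction, would need an unsymmetrical squaric ester whose two carbonyls a nucleophile cannot tell apart. With 14 the problem reduces to acidity. The forward steps must put benzyl on the two vinylogous-acid hydroxyls and then methyl on O6, with O5 held back by its hydrogen bond.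

**14 ⇒ 13 ⇒ 12.** The free hydroxyls at O6, O7 and O4' of 14 are traced back to two isopropyl ethers and one benzyl ether in 13. The O8–methyl bond of 13 is then cut to give hydroquinone 12. Isopropyl is preferred to methyl on the squarate because BCl3 removes it beside the methoxyls at C3 and C8. The 8-O-methyl is placed before the deprotection because in 12 the 8-OH is the only unchelated phenol. The forward steps need a mono-methylation without air oxidation of 12 and an ether cleavage that spares two methyl ethers.

**12 ⇒ 9 (key disconnection).** Ring A is opened at C8–C8a and folded back to a four-membered ring. 12 is the ring-expansion product of the 4-hydroxycyclobutenone 9, whose carbinol carbon is the future C5 and whose ring carbonyl is the future C8. The neighbouring cuts would either assemble ring C on a pre-made hexasubstituted benzene or introduce the ring A oxygens one at a time on an arene. This cut instead delivers the whole benzene ring with four C–O bonds in place in one thermal step without reagents. 9 is far simpler than 12: a monocyclic pyranone bearing a squarate adduct. The forward reaction requires outward rotation of the hydroxyl on ring opening and closure of the ketene onto pyranone C2.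

**9 ⇒ 6 + 7.** The bond between the carbinol carbon and pyranone C3 (future C4a–C5) is cut. This gives diisopropyl squarate 7 and a carbanion at the α-carbon of the pyranone, realised as the magnesium reagent 8 from iodide 6. The symmetric diester makes the two carbonyls equivalent, so only 1,2- against 1,4-addition has to be controlled. The metalated pyranone must survive long enough at low temperature to add once to 7.

**6 ⇒ 5 ⇒ 3 + 4.** The C5–I bond is removed to give 5, and the C2–aryl bond of 5 is cut to iodopyranone 3 and boronic acid 4. Cross-coupling at the vinylogous acyl iodide keeps ring B out of all ring-forming chemistry. Iodinating C5 after the coupling means only one carbon–halogen bond is present when palladium is used. The iodination must choose the pyranone α-carbon over ring B.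

**3 ⇒ 2 ⇒ 1.** 3 is the methyl ether of 2, and 2 is pyromeconic acid 1 iodinated next to its enolic hydroxyl. 1 is commercial and already contains ring C with the C3 oxygen and the C4 carbonyl of the target.

## Roads not taken

**Alternative 1:** Ring C would be closed last, at C3–C4 and C2=C3.
- **Cut:** C3 with its methoxyl is removed as a one-carbon ylide unit. This leaves the ring A benzoyl chloride A2, whose two ortho oxygens both carry the ring B acyl group as 4-benzyloxybenzoates.
- **Forward key step:** A2 acylates Ph3P=CHOMe (two equivalents, the second as base). The acyl ylide formed in the flask then olefinates the neighbouring aryl ester carbonyl in an intramolecular Wittig reaction to give chromone A1.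
- **Merits:** The route is convergent, the two esters of A2 are equivalent so either may close, and the 3-methoxyl arrives with the ylide. A1 already has O7 as benzyl and O6/O8 as methyl, so only ester hydrolysis at O5 and hydrogenolysis remain. That endgame is shorter than the five steps that follow the key step in the chosen plan.
- **Weak points:** A2 is a hexasubstituted benzoic acid derivative, so its preparation contains the whole ring A problem and would be long. Its acid chloride sits between two ortho acyloxy groups, while the aryl esters are themselves good acyl donors toward an unstabilised ylide, so acylation at the wrong carbonyl is likely. One aroyl group and half of the ylide are sacrificed.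
- **Comparison:** This road is better at the end and worse at the start. The chosen plan answers with the four ring A oxygens bought as one commercial reagent.

**Alternative 2:** Ring C would be closed at C4–C4a.
- **Cut:** That bond and the C3 carbonyl are traced back to a terminal alkyne, the aryl propargyl ether A4, built from a pentaoxygenated phenol and a 1-arylpropargyl unit.
- **Forward key step:** Ph3PAuNTf2 and a pyridine N-oxide oxidise the alkyne to an α-oxo gold carbene. Its carbon attacks the single free ortho position of ring A to give the chroman-3-one A3, racemic at C2.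
- **Merits:** The closure is mild, neutral and catalytic, with one possible site. O5/O7 (benzyl) and O6/O8 (methyl) are sorted before the ring is made, so no late differentiation of phenols is needed. In this respect it is better than the chosen plan.
- **Weak points:** A3 is at the wrong oxidation level, with C4 as CH2 and C2 as sp3. The flavonol then needs a C4 oxidation, a dehydrogenation and an O3 methylation whose enol regiochemistry (toward C2 or C4) is itself uncertain. The doubly activated propargylic C–O bond of A4 ionises easily under a cationic gold catalyst. The phenol component again needs a multistep arene synthesis.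
- **Comparison:** The chosen plan keeps ring C at its final oxidation level from the first step and never makes a centre that must be destroyed by redox steps. It pays with the phenol sorting at the end.

**Alternative 3:** No ring would be made late.
- **Cut:** The C6–OMe and C8–OMe bonds are cut back to the C–Br bonds of dibromide A6. A6 would come from brominating a 7,4'-dibenzylated 5-hydroxy-3-methoxyflavone at its two activated ring A positions.
- **Forward key step:** NaOMe with CuBr in DMF–MeOH replaces both bromides (Ullmann-type methoxylation) to give A5. A5 is the same compound as 16 of the chosen route, one hydrogenolysis from the target.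
- **Merits:** This is the shortest road by a clear margin, from cheap flavonol-type materials, and in step count it is better than the chosen plan.
- **Weak points:** Two substitutions must both go to completion at carbons flanked on each side by oxygen substituents. Under NaOMe the 5-OH is a phenoxide, which makes ring A electron-rich and slows the copper-mediated substitution. Protodebromination would give 6- or 8-monomethoxy congeners that are hard to separate from A5. Hot methoxide also attacks C2 of the pyranone.
- **Comparison:** If the double methoxylation is clean, this road wins. The chosen plan sets against it that no C–O bond is forged on a crowded arene, since all four arrive with the squarate, so under-oxygenated congeners cannot form.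

Key step: step 6

Remark: the target is achiral. Carbinol 9 and dienone 11 are racemic and their centres vanish on aromatisation, so no configuration has to be set anywhere.

## Route

Step 1
Reactants: 1 pyromeconic acid (3-hydroxy-4H-pyran-4-one)
Product: 2 3-hydroxy-2-iodo-4H-pyran-4-one
Conditions: NIS (1.05 equiv), MeCN, 0 °C → rt
Reagents that add atoms: N-iodosuccinimide, O=C1CCC(=O)N1I
Why: Electrophilic iodination of an enol: in 3-hydroxy-4-pyranones the carbon ortho to the enolic hydroxyl (C2) is the established site of halogenation, Mannich and aldol-type substitution, so the iodine should enter there only.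

Step 2
Reactants: 2 3-hydroxy-2-iodo-4H-pyran-4-one
Product: 3 2-iodo-3-methoxy-4H-pyran-4-one
Conditions: MeI, K2CO3, acetone, rt
Reagents that add atoms: iodomethane, CI
Why: Williamson O-methylation of the acidic enolic hydroxyl, as for maltol and kojic acid ethers; mild carbonate in acetone spares the vinylogous acyl iodide.

Step 3
Reactants: 3 2-iodo-3-methoxy-4H-pyran-4-one; 4 4-(benzyloxy)phenylboronic acid
Product: 5 2-[4-(benzyloxy)phenyl]-3-methoxy-4H-pyran-4-one
Conditions: Pd(PPh3)4 (5 mol %), K2CO3, dioxane–H2O, 80 °C
Reagents that add atoms: none
Why: Suzuki–Miyaura coupling; the C2–I bond is a vinylogous acyl iodide that adds readily to zerovalent palladium, and halopyranones and halochromones are standard partners under aqueous carbonate.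

Step 4
Reactants: 5 2-[4-(benzyloxy)phenyl]-3-methoxy-4H-pyran-4-one
Product: 6 2-[4-(benzyloxy)phenyl]-5-iodo-3-methoxy-4H-pyran-4-one
Conditions: I2 (0.6 equiv), (NH4)2Ce(NO3)6 (1.1 equiv), MeCN, 60 °C
Reagents that add atoms: iodine, II
Why: Electrophilic α-iodination of the vinylogous ester with I2 and the tetravalent cerium oxidant, the method used to make 3-iodoflavones; C5 is the only enol-ether-type carbon of the pyranone (activated by O1 through C6), while ring B is deactivated by conjugation with the pyranone carbonyl.

Step 5
Reactants: 6 2-[4-(benzyloxy)phenyl]-5-iodo-3-methoxy-4H-pyran-4-one; 7 diisopropyl squarate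
Product: 9 4-{6-[4-(benzyloxy)phenyl]-5-methoxy-4-oxo-4H-pyran-3-yl}-4-hydroxy-2,3-diisopropoxycyclobut-2-en-1-one (racemic), via pyranonylmagnesium chloride 8 (not isolated)
Conditions: iPrMgCl·LiCl (1.05 equiv), THF, −78 °C; then 7, −78 °C; aq. NH4Cl
Reagents that add atoms: none
Why: Iodine–magnesium exchange on a cyclic α-iodo-β-alkoxy enone, as established for 5-iodouracils and 5-iodo-1,3-dioxin-4-ones, gives alkenylmagnesium 8, which is kept at −78 °C to suppress β-elimination of the ring oxygen. Its 1,2-addition to one carbonyl of the symmetric squarate is the standard entry to 4-hydroxycyclobutenones; the new carbinol centre is formed racemic and is erased in step 6.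

Step 6
Reactants: 9 4-{6-[4-(benzyloxy)phenyl]-5-methoxy-4-oxo-4H-pyran-3-yl}-4-hydroxy-2,3-diisopropoxycyclobut-2-en-1-one (racemic)
Product: 12 2-[4-(benzyloxy)phenyl]-5,8-dihydroxy-6,7-diisopropoxy-3-methoxy-4H-chromen-4-one, via dienylketene 10 (not isolated), via 8aH-dienone 11 (not isolated)
Conditions: degassed toluene, 110 °C, Ar
Reagents that add atoms: none
Why: Moore rearrangement, the thermal ring expansion of a 4-alkenyl-4-hydroxycyclobutenone, with the C3=C2 bond of the 4-pyranone serving as the alkenyl unit. Heating opens the C1–C4 bond of the cyclobutenone in a conrotatory 4-electron electrocyclic process to the dienylketene 10. The hydroxyl, the strongest donor on C4, rotates outward (torquoselectivity), which turns the pyranonyl group inward, cis to the ketene as closure requires, and keeps the OH away from the ketene so that lactonisation to a furanone should not compete. Ring A then closes by a thermal disrotatory 6-electron electrocyclisation in which the ketene carbon bonds to pyranone C2 (future C8a) to give the 8aH-dienone 11; the other neighbour of pyranone C3 is the C4 carbonyl, which is not in linear conjugation, so there is a single site of closure. Enolisation of 11 with loss of the 8a hydrogen aromatises ring A to the hydroquinone 12, and this is the driving force. The carbinol carbon becomes C5, the two alkoxy carbons C6 and C7, and the ketene carbon C8, so all four squarate oxygens arrive in place, and the symmetric squarate leaves no regiochemical question. The centres of 9 and 11 are both erased, so no stereocontrol is needed. The step needs the correct sense of ring opening, secured by the hydroxyl donor, and the absence of oxygen, secured by degassed solvent under argon because 12 is an electron-rich hydroquinone.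

Step 7
Reactants: 12 2-[4-(benzyloxy)phenyl]-5,8-dihydroxy-6,7-diisopropoxy-3-methoxy-4H-chromen-4-one
Product: 13 2-[4-(benzyloxy)phenyl]-5-hydroxy-6,7-diisopropoxy-3,8-dimethoxy-4H-chromen-4-one
Conditions: MeI (1.1 equiv), K2CO3 (1.2 equiv), degassed acetone, rt, Ar
Reagents that add atoms: iodomethane, CI
Why: Williamson methylation under chelation control: the 5-OH is locked in a hydrogen bond to the C4 carbonyl and is not alkylated by K2CO3 and one equivalent of MeI at room temperature, so the methyl goes to the free 8-OH; exclusion of air prevents oxidation to the 5,8-quinone.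

Step 8
Reactants: 13 2-[4-(benzyloxy)phenyl]-5-hydroxy-6,7-diisopropoxy-3,8-dimethoxy-4H-chromen-4-one
Product: 14 5,6,7-trihydroxy-2-(4-hydroxyphenyl)-3,8-dimethoxy-4H-chromen-4-one
Conditions: BCl3 (8 equiv), C6HMe5 (3 equiv), CH2Cl2, −78 → 0 °C; H2O
Reagents that add atoms: none
Why: Lewis-acid dealkylation: BCl3 cleaves isopropyl and benzyl aryl ethers at or below 0 °C while methyl aryl ethers persist, which is the basis for using isopropyl as a phenol protecting group beside methoxyls. Pentamethylbenzene traps the benzyl cation, and the C4 carbonyl is already engaged by the boron bound to O5, so the 3-OMe is not activated.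

Step 9
Reactants: 14 5,6,7-trihydroxy-2-(4-hydroxyphenyl)-3,8-dimethoxy-4H-chromen-4-one
Product: 15 7-(benzyloxy)-2-[4-(benzyloxy)phenyl]-5,6-dihydroxy-3,8-dimethoxy-4H-chromen-4-one
Conditions: BnBr (2.1 equiv), K2CO3 (2.2 equiv), DMF, 0 °C → rt, Ar
Reagents that add atoms: benzyl bromide, BrCc1ccccc1
Why: Acidity-controlled Williamson benzylation: 7-OH and 4'-OH are para-conjugated to the C4 carbonyl and ionise first, 6-OH is an ordinary phenol and 5-OH is chelated. This is the same order that allows selective 7-O-benzylation of 5,6,7-trihydroxyflavones, so two equivalents of BnBr should stop at the 7,4'-dibenzyl ether.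

Step 10
Reactants: 15 7-(benzyloxy)-2-[4-(benzyloxy)phenyl]-5,6-dihydroxy-3,8-dimethoxy-4H-chromen-4-one
Product: 16 7-(benzyloxy)-2-[4-(benzyloxy)phenyl]-5-hydroxy-3,6,8-trimethoxy-4H-chromen-4-one
Conditions: MeI (1.5 equiv), K2CO3, acetone, 40 °C
Reagents that add atoms: iodomethane, CI
Why: Williamson methylation of the only unchelated phenol, 6-OH; the 5-OH stays hydrogen-bonded to C4=O, as in the standard conversion of 7-O-benzyl-5,6-dihydroxyflavones into 5-hydroxy-6-methoxyflavones.

Step 11
Reactants: 16 7-(benzyloxy)-2-[4-(benzyloxy)phenyl]-5-hydroxy-3,6,8-trimethoxy-4H-chromen-4-one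
Product: 17 5,7-dihydroxy-2-(4-hydroxyphenyl)-3,6,8-trimethoxy-4H-chromen-4-one
Conditions: H2 (1 atm), 10% Pd/C, EtOAc–MeOH, rt
Reagents that add atoms: none
Why: Catalytic hydrogenolysis of the two benzyl aryl ethers; the tetrasubstituted C2=C3 bond of the flavone is part of a vinylogous ester and is not reduced at one atmosphere.

## Compound list

1 | pyromeconic acid (3-hydroxy-4H-pyran-4-one) | O=c1ccocc1O | starting material
2 | 3-hydroxy-2-iodo-4H-pyran-4-one | O=c1ccoc(I)c1O | intermediate
3 | 2-iodo-3-methoxy-4H-pyran-4-one | COc1c(I)occc1=O | intermediate
4 | 4-(benzyloxy)phenylboronic acid | OB(O)c1ccc(OCc2ccccc2)cc1 | starting material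
5 | 2-[4-(benzyloxy)phenyl]-3-methoxy-4H-pyran-4-one | COc1c(-c2ccc(OCc3ccccc3)cc2)occc1=O | intermediate
6 | 2-[4-(benzyloxy)phenyl]-5-iodo-3-methoxy-4H-pyran-4-one | COc1c(-c2ccc(OCc3ccccc3)cc2)occ(I)c1=O | intermediate
7 | diisopropyl squarate (3,4-diisopropoxycyclobut-3-ene-1,2-dione) | CC(C)OC1=C(OC(C)C)C(=O)C1=O | starting material
8 | {6-[4-(benzyloxy)phenyl]-5-methoxy-4-oxo-4H-pyran-3-yl}magnesium chloride (not isolated) | COc1c(-c2ccc(OCc3ccccc3)cc2)occ([Mg]Cl)c1=O | intermediate
9 | 4-{6-[4-(benzyloxy)phenyl]-5-methoxy-4-oxo-4H-pyran-3-yl}-4-hydroxy-2,3-diisopropoxycyclobut-2-en-1-one (racemic) | CC(C)OC1=C(OC(C)C)C(O)(c2coc(-c3ccc(OCc4ccccc4)cc3)c(OC)c2=O)C1=O | intermediate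
10 | (3Z)-4-{6-[4-(benzyloxy)phenyl]-5-methoxy-4-oxo-4H-pyran-3-yl}-4-hydroxy-2,3-diisopropoxybuta-1,3-dien-1-one (dienylketene, not isolated) | CC(C)OC(=C=O)/C(OC(C)C)=C(/O)c1coc(-c2ccc(OCc3ccccc3)cc2)c(OC)c1=O | intermediate
11 | 2-[4-(benzyloxy)phenyl]-5-hydroxy-6,7-diisopropoxy-3-methoxy-8aH-chromene-4,8-dione (racemic, not isolated) | CC(C)OC1=C(OC(C)C)C(O)=C2C(=O)C(OC)=C(c3ccc(OCc4ccccc4)cc3)OC2C1=O | intermediate
12 | 2-[4-(benzyloxy)phenyl]-5,8-dihydroxy-6,7-diisopropoxy-3-methoxy-4H-chromen-4-one | COc1c(-c2ccc(OCc3ccccc3)cc2)oc2c(O)c(OC(C)C)c(OC(C)C)c(O)c2c1=O | intermediate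
13 | 2-[4-(benzyloxy)phenyl]-5-hydroxy-6,7-diisopropoxy-3,8-dimethoxy-4H-chromen-4-one | COc1c(-c2ccc(OCc3ccccc3)cc2)oc2c(OC)c(OC(C)C)c(OC(C)C)c(O)c2c1=O | intermediate
14 | 5,6,7-trihydroxy-2-(4-hydroxyphenyl)-3,8-dimethoxy-4H-chromen-4-one | COc1c(-c2ccc(O)cc2)oc2c(OC)c(O)c(O)c(O)c2c1=O | intermediate
15 | 7-(benzyloxy)-2-[4-(benzyloxy)phenyl]-5,6-dihydroxy-3,8-dimethoxy-4H-chromen-4-one | COc1c(-c2ccc(OCc3ccccc3)cc2)oc2c(OC)c(OCc3ccccc3)c(O)c(O)c2c1=O | intermediate
16 | 7-(benzyloxy)-2-[4-(benzyloxy)phenyl]-5-hydroxy-3,6,8-trimethoxy-4H-chromen-4-one | COc1c(-c2ccc(OCc3ccccc3)cc2)oc2c(OC)c(OCc3ccccc3)c(OC)c(O)c2c1=O | intermediate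
17 | 5,7-dihydroxy-2-(4-hydroxyphenyl)-3,6,8-trimethoxy-4H-chromen-4-one | COc1c(O)c(OC)c2oc(-c3ccc(O)cc3)c(OC)c(=O)c2c1O | target

## Step count and least certain steps

Total: 11 steps. Longest linear sequence: 11 steps, from 1 to 17; 4 and 7 are purchased and enter in steps 3 and 5.

**Step 6 (key step).** The closure of ketene 10 onto pyranone C2 interrupts the cyclic conjugation of the pyranone and may be slow. The ketene could then be consumed by lactonisation with the free hydroxyl, if some ring opening occurs with the hydroxyl inward, or by oligomerisation. The hydroquinone product may also be oxidised by traces of air during the reaction. The fallback changes the substrate to a carbinol ether, for which ring expansion to mono-protected hydroquinones is known. It sets out from 9, which is silylated with Et3SiOTf and 2,6-lutidine to 4-{6-[4-(benzyloxy)phenyl]-5-methoxy-4-oxo-4H-pyran-3-yl}-2,3-diisopropoxy-4-(triethylsilyloxy)cyclobut-2-en-1-one F1. The silyloxy group still rotates outward but cannot trap the ketene. Thermolysis in toluene or p-xylene should give 2-[4-(benzyloxy)phenyl]-8-hydroxy-6,7-diisopropoxy-3-methoxy-5-(triethylsilyloxy)-4H-chromen-4-one F2, a mono-protected hydroquinone that cannot form a quinone. Methylation with MeI and K2CO3 gives 2-[4-(benzyloxy)phenyl]-6,7-diisopropoxy-3,8-dimethoxy-5-(triethylsilyloxy)-4H-chromen-4-one F3, and Bu4NF buffered with AcOH removes the silyl group. The fallback comes back to the route at 13.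

**Step 5.** The magnesiated pyranone 8 may fragment by β-elimination of the ring oxygen, giving an alkynyl ketone, or iPrMgCl·LiCl may add to C6 of the pyranone before exchange. Addition of 8 at the vinylogous ester carbon of 7 instead of the carbonyl is a further risk. The fallback replaces the basic magnesium species by a zinc reagent. It sets out from 6, into which zinc dust activated with LiCl in THF is inserted to give {6-[4-(benzyloxy)phenyl]-5-methoxy-4-oxo-4H-pyran-3-yl}zinc iodide F4. This species does not eliminate at room temperature. It is added to 7 with MgCl2 as Lewis-acid promoter, the known way of bringing organozinc halides to add to carbonyl groups, and the fallback comes back at 9.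

**Step 4.** Iodination may take place on ring B ortho to the benzyloxy group in competition with pyranone C5, or both may occur. The fallback changes the order so that no arene is present during iodination. It sets out from 3, which is iodinated under the same conditions to 2,5-diiodo-3-methoxy-4H-pyran-4-one F5. One equivalent of 4 is then coupled under the conditions of step 3, relying on the faster oxidative addition at the β-iodide (C2, vinylogous acyl iodide) over the α-iodide (C5), as seen with α,β-dihaloenones. It comes back at 6.

**Step 7.** The hydroquinone monoanion may be oxidised to the quinone by adventitious oxygen, or both phenols may be methylated. The fallback accepts the oxidation and purifies at the quinone level. It sets out from 12, which is oxidised with Ag2O to 2-[4-(benzyloxy)phenyl]-6,7-diisopropoxy-3-methoxy-4H-chromene-4,5,8-trione F6, a stable compound that can be chromatographed. Reductive methylation follows (aqueous Na2S2O4, then Me2SO4 and K2CO3 with the reductant still present); chelation again directs the methyl to O8, and the fallback comes back at 13.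

**Step 9.** Benzylation may spill over to O6, or stall at O7, which is flanked by the 6-OH and the 8-OMe. The 5,6,7-trihydroxy ring may also be oxidised while it is held as a polyanion in carbonate. The fallback replaces phenoxide alkylation by a Mitsunobu etherification (BnOH, PPh3, diisopropyl azodicarboxylate, THF). Only the most acidic phenols, 7-OH and 4'-OH, are deprotonated by the betaine, and no carbonate base is present. It sets out from 14, comes back at 15 and makes no new compound.

## Further compounds

F1 | step 6 | 4-{6-[4-(benzyloxy)phenyl]-5-methoxy-4-oxo-4H-pyran-3-yl}-2,3-diisopropoxy-4-(triethylsilyloxy)cyclobut-2-en-1-one (racemic) | CC(C)OC1=C(OC(C)C)C(O[Si](CC)(CC)CC)(c2coc(-c3ccc(OCc4ccccc4)cc3)c(OC)c2=O)C1=O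
F2 | step 6 | 2-[4-(benzyloxy)phenyl]-8-hydroxy-6,7-diisopropoxy-3-methoxy-5-(triethylsilyloxy)-4H-chromen-4-one | COc1c(-c2ccc(OCc3ccccc3)cc2)oc2c(O)c(OC(C)C)c(OC(C)C)c(O[Si](CC)(CC)CC)c2c1=O
F3 | step 6 | 2-[4-(benzyloxy)phenyl]-6,7-diisopropoxy-3,8-dimethoxy-5-(triethylsilyloxy)-4H-chromen-4-one | COc1c(-c2ccc(OCc3ccccc3)cc2)oc2c(OC)c(OC(C)C)c(OC(C)C)c(O[Si](CC)(CC)CC)c2c1=O
F4 | step 5 | {6-[4-(benzyloxy)phenyl]-5-methoxy-4-oxo-4H-pyran-3-yl}zinc iodide | COc1c(-c2ccc(OCc3ccccc3)cc2)occ([Zn]I)c1=O
F5 | step 4 | 2,5-diiodo-3-methoxy-4H-pyran-4-one | COc1c(I)occ(I)c1=O
F6 | step 7 | 2-[4-(benzyloxy)phenyl]-6,7-diisopropoxy-3-methoxy-4H-chromene-4,5,8-trione | COC1=C(c2ccc(OCc3ccccc3)cc2)OC2=C(C1=O)C(=O)C(OC(C)C)=C(OC(C)C)C2=O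
F0 | step 9 | none | none
A1 | alternative 1 | 7-(benzyloxy)-2-[4-(benzyloxy)phenyl]-3,6,8-trimethoxy-4-oxo-4H-chromen-5-yl 4-(benzyloxy)benzoate | COc1c(-c2ccc(OCc3ccccc3)cc2)oc2c(OC)c(OCc3ccccc3)c(OC)c(OC(=O)c3ccc(OCc4ccccc4)cc3)c2c1=O
A2 | alternative 1 | 4-(benzyloxy)-2,6-bis{[4-(benzyloxy)benzoyl]oxy}-3,5-dimethoxybenzoyl chloride | O=C(Cl)c1c(OC(=O)c2ccc(OCc3ccccc3)cc2)c(OC)c(OCc2ccccc2)c(OC)c1OC(=O)c1ccc(OCc2ccccc2)cc1
A3 | alternative 2 | 5,7-bis(benzyloxy)-2-[4-(benzyloxy)phenyl]-6,8-dimethoxychroman-3-one (racemic) | O=C1Cc2c(OCc3ccccc3)c(OC)c(OCc3ccccc3)c(OC)c2OC1c1ccc(OCc2ccccc2)cc1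
A4 | alternative 2 | 1,3-bis(benzyloxy)-5-({1-[4-(benzyloxy)phenyl]prop-2-yn-1-yl}oxy)-2,4-dimethoxybenzene (racemic) | C#CC(Oc1cc(OCc2ccccc2)c(OC)c(OCc2ccccc2)c1OC)c1ccc(OCc2ccccc2)cc1
A5 | alternative 3 | 7-(benzyloxy)-2-[4-(benzyloxy)phenyl]-5-hydroxy-3,6,8-trimethoxy-4H-chromen-4-one | COc1c(-c2ccc(OCc3ccccc3)cc2)oc2c(OC)c(OCc3ccccc3)c(OC)c(O)c2c1=O
A6 | alternative 3 | 7-(benzyloxy)-2-[4-(benzyloxy)phenyl]-6,8-dibromo-5-hydroxy-3-methoxy-4H-chromen-4-one | COc1c(-c2ccc(OCc3ccccc3)cc2)oc2c(Br)c(OCc3ccccc3)c(Br)c(O)c2c1=O
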